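**Retrosynthetic overview**

- The target is traced back to 2-henicosyl-1H-pyrrole by Vilsmeier formylation at the free α-carbon (C2–CHO, last step). The pyrrole, the only ring, is traced back to 4-oxopentacosanal (as its dimethyl acetal) by Paal–Knorr condensation with ammonia (N1–C2 and N1–C5, step 4).
- The saturated keto acetal comes from a conjugated ynone by hydrogenation. The ynone comes from three components in one pot: 1-bromooctadecane, 1,3-dilithiopropyne and the Weinreb amide of 4,4-dimethoxybutanoic acid.
- With the chain numbered C1', C2', … from ring carbon C5, the key bond C3'–C4' is made first, as an sp3–sp3 SN2 alkylation of the propargylic carbanion. The acetylide left behind then acylates at the future ring carbon C5 (bond C1'–C5).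
- Enabling feature: ring carbon C5 (bound to N1) bears an unbranched, unfunctionalised chain whose C3' lies exactly two carbons from C5, and C3/C4 of the pyrrole are unsubstituted. C3'–C2'–C1' therefore maps onto propyne (propargylic CH2 plus C≡C, hydrogenated later), and C5–C4–C3–C2 onto a 4-oxobutanal unit with C5 at the acyl oxidation level.

Key step: step 2

Remark: the target has no stereocentre or double-bond geometry to control; propyne, 1-bromooctadecane and methyl 4,4-dimethoxybutanoate are taken as purchased.

**Route**

Step 1
Reactants: 1 methyl 4,4-dimethoxybutanoate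
Product: 2 4,4-dimethoxy-N-methoxy-N-methylbutanamide
Conditions: MeNH(OMe)·HCl (1.5 equiv), i-PrMgCl (3 equiv), THF, −20 → 0 °C
Reagents that add atoms: N,O-dimethylhydroxylamine hydrochloride, CNOC.Cl
Why: Weinreb amidation of an ester with the chloromagnesium amide of N,O-dimethylhydroxylamine is a standard acyl substitution that leaves the dimethyl acetal untouched and provides an acyl donor that stops at the ketone stage.

Step 2
Reactants: 3 propyne; 4 1-bromooctadecane; 2 4,4-dimethoxy-N-methoxy-N-methylbutanamide
Product: 8 1,1-dimethoxypentacos-5-yn-4-one, via 1,3-dilithiopropyne 5 (not isolated), via lithium henicos-1-yn-1-ide 6 (not isolated), via lithium hemiaminal alkoxide 7 (not isolated)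
Conditions: 3 (1.0 equiv), n-BuLi (2.0 equiv), TMEDA, THF–hexane, −78 → 0 °C; 4 (1.05 equiv), −30 °C → rt; 2 (0.95 equiv), −78 → −20 °C; AcOH, −78 °C, then H2O
Reagents that add atoms: none
Why: Double deprotonation of propyne gives dianion 5, whose sp3 propargylic carbanion is far more nucleophilic than its sp acetylide terminus and should displace bromide from 4 by SN2, forming the C3'–C4' sp3–sp3 bond and leaving the C21 acetylide 6; this adds to Weinreb amide 2 to give the N,O-chelated tetrahedral adduct 7, which should persist until the cold acidic quench and then collapse to ynone 8. The closest known reaction type is the sequential one-pot trapping of 1,3-dilithiopropyne with two different electrophiles (alkyl halide at the propargylic carbon, carbonyl electrophile at the acetylide), combined with the Weinreb ketone synthesis with lithium acetylides. No ring is closed and no stereocentre is formed in this step. Site selectivity between the two carbanionic carbons is secured by the large reactivity gap between the sp3 and sp centres and by the inertness of a lithium acetylide towards a primary bromide in THF without a dipolar cosolvent; mono-addition to the carbonyl is secured by chelate 7; and adding the bromide before the amide, in slight excess over the dianion, keeps the amide from meeting unreacted dianion. The product should carry the whole C25 chain (4 carbons from the amide, 3 from propyne, 18 from the bromide) with C5 at the ketone level and C2 at the aldehyde level, i.e. the complete Paal–Knorr precursor, from three simple components.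

Step 3
Reactants: 8 1,1-dimethoxypentacos-5-yn-4-one
Product: 9 1,1-dimethoxypentacosan-4-one
Conditions: H2 (1 atm), 10% Pd/C, EtOAc, trace K2CO3, rt
Reagents that add atoms: none
Why: Heterogeneous catalytic hydrogenation over Pd/C should saturate the conjugated C≡C bond to CH2–CH2 while the dialkyl ketone and the acetal (kept neutral by the carbonate) stay intact, which removes the temporary alkyne oxidation level of the C3 linchpin without changing the carbon skeleton.

Step 4
Reactants: 9 1,1-dimethoxypentacosan-4-one
Product: 11 2-henicosyl-1H-pyrrole, via 4-oxopentacosanal 10 (not isolated)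
Conditions: NH4OAc (10 equiv), AcOH–H2O–THF, 70 °C, N2
Reagents that add atoms: ammonium acetate, CC(=O)[O-].[NH4+]
Why: In buffered aqueous acetic acid the acetal should hydrolyse to keto aldehyde 10, which undergoes Paal–Knorr condensation with ammonia (two C–N condensations, loss of two waters) to the aromatic pyrrole, the acetate buffer being too weakly acidic to polymerise the 2-alkylpyrrole.

Step 5
Reactants: 11 2-henicosyl-1H-pyrrole
Product: 13 5-henicosyl-1H-pyrrole-2-carbaldehyde, via pyrrolylmethylene iminium chloride 12 (not isolated)
Conditions: POCl3 (1.1 equiv), DMF, ClCH2CH2Cl, 0 °C → rt; then 2 M aq NaOH, 0 °C → rt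
Reagents that add atoms: N,N-dimethylformamide, CN(C)C=O; water, O
Why: Vilsmeier–Haack formylation, in which the chloroiminium ion from POCl3/DMF should attack the only free α-position of 11 (strongly preferred over the β-positions) and the iminium salt 12 is hydrolysed by aqueous base to the aldehyde.

**Compound list**

1 | methyl 4,4-dimethoxybutanoate | COC(OC)CCC(=O)OC | starting material
2 | 4,4-dimethoxy-N-methoxy-N-methylbutanamide | COC(OC)CCC(=O)N(C)OC | intermediate
3 | propyne | CC#C | starting material
4 | 1-bromooctadecane | CCCCCCCCCCCCCCCCCCBr | starting material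
5 | 1,3-dilithiopropyne | [Li]CC#C[Li] | intermediate
6 | lithium henicos-1-yn-1-ide | [Li]C#CCCCCCCCCCCCCCCCCCCC | intermediate
7 | lithium 4-[methoxy(methyl)amino]-1,1-dimethoxypentacos-5-yn-4-olate (racemic, transient) | COC(OC)CCC(O[Li])(N(C)OC)C#CCCCCCCCCCCCCCCCCCCC | intermediate
8 | 1,1-dimethoxypentacos-5-yn-4-one | COC(OC)CCC(=O)C#CCCCCCCCCCCCCCCCCCCC | intermediate
9 | 1,1-dimethoxypentacosan-4-one | COC(OC)CCC(=O)CCCCCCCCCCCCCCCCCCCCC | intermediate
10 | 4-oxopentacosanal | O=CCCC(=O)CCCCCCCCCCCCCCCCCCCCC | intermediate
11 | 2-henicosyl-1H-pyrrole | CCCCCCCCCCCCCCCCCCCCCc1ccc[nH]1 | intermediate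
12 | N-[(5-henicosyl-1H-pyrrol-2-yl)methylidene]-N-methylmethanaminium chloride | CCCCCCCCCCCCCCCCCCCCCc1ccc(C=[N+](C)C)[nH]1.[Cl-] | intermediate
13 | 5-henicosyl-1H-pyrrole-2-carbaldehyde | CCCCCCCCCCCCCCCCCCCCCc1ccc(C=O)[nH]1 | target

**Summary**

Total step count: 5. Longest linear sequence: 5 steps (1 → 2 → 8 → 9 → 11 → 13); the propyne and bromide branches enter at step 2.

**Steps most likely to fail**

Step 2 (key step). The ambident propargyl/allenyl dianion may be alkylated at the wrong terminus, the strongly basic dianion may dehydrobrominate the primary bromide, or unreacted dianion may be carried into the acylation and consume the amide. The fallback replaces the one-pot dianion linchpin by a stepwise silyl-masked monoanion sequence that makes the same C3'–C4' bond. It sets out from 4: commercial 1-(trimethylsilyl)propyne is lithiated at its methyl group (n-BuLi, TMEDA, Et2O, −78 → 0 °C) and alkylated with 4, which should give trimethyl(henicos-1-yn-1-yl)silane F1. Desilylation (K2CO3, MeOH, rt) should give henicos-1-yne F2. Deprotonation (n-BuLi, THF, −78 °C) and addition of amide 2 should then give ynone 8, where the route is rejoined.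

Step 4. The liberated keto aldehyde may undergo aldol self-condensation before ring closure, and the acid-sensitive N–H pyrrole may oligomerise during the condensation. The fallback brings the nitrogen in with the electrophile instead of by late condensation. It sets out from acetylide 6 (made from 3 and 4 as in step 2): trapping with commercial 1-Boc-pyrrolidin-2-one (THF, −78 °C) should open the N-acyl lactam to tert-butyl (4-oxopentacos-5-yn-1-yl)carbamate F3. Hydrogenation (H2, Pd/C, EtOAc) should give tert-butyl (4-oxopentacosyl)carbamate F4. TFA/CH2Cl2 followed by NaHCO3 should remove the carbamate and close the cyclic imine 5-henicosyl-3,4-dihydro-2H-pyrrole F5. Dehydrogenation over Pd/C in refluxing mesitylene should aromatise it to 11, where the route is rejoined.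

Step 5. The electron-rich 2-alkylpyrrole may oligomerise under the acid-generating conditions, or may be formylated more than once. The fallback replaces electrophilic substitution by directed metalation. It sets out from 11: N-protection (Boc2O, DMAP, MeCN) should give tert-butyl 2-henicosyl-1H-pyrrole-1-carboxylate F6. α-Lithiation at the remaining free α-carbon (LiTMP, THF, −78 °C) and quenching with DMF should give tert-butyl 2-formyl-5-henicosyl-1H-pyrrole-1-carboxylate F7. Methanolysis of the carbamate (K2CO3, MeOH, rt) should give 13 directly.

Further compounds
F1 | step 2 | trimethyl(henicos-1-yn-1-yl)silane | C[Si](C)(C)C#CCCCCCCCCCCCCCCCCCCC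
F2 | step 2 | henicos-1-yne | C#CCCCCCCCCCCCCCCCCCCC
F3 | step 4 | tert-butyl (4-oxopentacos-5-yn-1-yl)carbamate | CC(C)(C)OC(=O)NCCCC(=O)C#CCCCCCCCCCCCCCCCCCCC
F4 | step 4 | tert-butyl (4-oxopentacosyl)carbamate | CC(C)(C)OC(=O)NCCCC(=O)CCCCCCCCCCCCCCCCCCCCC
F5 | step 4 | 5-henicosyl-3,4-dihydro-2H-pyrrole | CCCCCCCCCCCCCCCCCCCCCC1=NCCC1
F6 | step 5 | tert-butyl 2-henicosyl-1H-pyrrole-1-carboxylate | CCCCCCCCCCCCCCCCCCCCCc1cccn1C(=O)OC(C)(C)C
F7 | step 5 | tert-butyl 2-formyl-5-henicosyl-1H-pyrrole-1-carboxylate | CCCCCCCCCCCCCCCCCCCCCc1ccc(C=O)n1C(=O)OC(C)(C)C
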